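**Strategy.** The ten-membered carbocycle is closed last at C1–C2 (germacrane numbering). The key step exploits the C2–C3 ethano bridge that separates the Z C4=C5 alkene from C1 of the C1=C10 enoate, the precursor of the 1,10-epoxide. One-pot 9-BBN hydroboration of a diene terminus and intramolecular B-alkyl Suzuki–Miyaura coupling with an E enol tosylate join sp3 C2 to sp2 C1 and fix both ring alkenes as cis. The precursor is an open chain that already carries the trans-fused α-methylene lactone, the C8 ester and the silylated C9 alcohol; it comes from an indium Barbier union of a bromomethylbutenolide with a malate-derived aldehyde.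

Key step: step 11

Remark: germacrane numbering (ring C1–C10, lactone carbons C11–C13, ester carbon C14, methyl C15) is used in the text; TBS = tert-butyldimethylsilyl, Ts = 4-methylbenzenesulfonyl; compounds 1, 3, 10 and 16 are taken as commercial.

Step 1
Reactants: 1 (2Z)-3-methylpent-2-en-4-yn-1-ol
Product: 2 (2Z)-3-methylpenta-2,4-dien-1-ol
Conditions: H2 (1 atm), Pd/CaCO3 poisoned with Pb(OAc)2, quinoline, EtOAc, 0 °C
Reagents that add atoms: none
Why: Lindlar semihydrogenation should stop at the vinyl stage because the poisoned palladium surface reduces the terminal alkyne much faster than the conjugated diene it creates, and the existing Z double bond (the later C4=C5) is not touched.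

Step 2
Reactants: 2 (2Z)-3-methylpenta-2,4-dien-1-ol; 3 tert-butyldimethyl(prop-2-yn-1-yloxy)silane
Product: 5 (4R,5Z)-6-methyl-1-(TBS-oxy)octa-5,7-dien-2-yn-4-ol, via dienal 4 (not isolated)
Conditions: MnO2, toluene, 0 °C, filtration; then 3, Me2Zn, (S,S)-ProPhenol ligand (2,6-bis{[2-(hydroxydiphenylmethyl)pyrrolidin-1-yl]methyl}-4-methylphenol, 20 mol %), Ph3P=O, toluene, 4 °C
Reagents that add atoms: none
Why: Neutral allylic oxidation keeps the Z geometry of the labile dienal, which is used as its cold solution in a dinuclear-zinc catalysed asymmetric alkynylation of an enal that sets C6; the (S,S) ligand is expected to give 4R and its enantiomer is the remedy should the sense be opposite.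

Step 3
Reactants: 5 (4R,5Z)-6-methyl-1-(TBS-oxy)octa-5,7-dien-2-yn-4-ol
Product: 7 (2Z,4R,5Z)-2-iodo-6-methyl-1-(TBS-oxy)octa-2,5,7-trien-4-ol, via vinylalanate 6 (not isolated)
Conditions: NaAlH2(OCH2CH2OMe)2, THF, 0 °C; then N-iodosuccinimide, THF, −78 °C
Reagents that add atoms: N-iodosuccinimide, O=C1CCC(=O)N1I
Why: Hydroxyl-directed trans-hydroalumination of the propargylic alcohol places aluminium on the distal alkyne carbon (C11) inside a five-membered alkoxyaluminate, so iodinolysis with retention should give the Z iodoalkene with iodine cis to the carbinol carbon.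

Step 4
Reactants: 7 (2Z,4R,5Z)-2-iodo-6-methyl-1-(TBS-oxy)octa-2,5,7-trien-4-ol
Product: 8 (5R)-5-[(1Z)-2-methylbuta-1,3-dien-1-yl]-3-[(TBS-oxy)methyl]furan-2(5H)-one
Conditions: CO (1 atm), PdCl2(PPh3)2 (5 mol %), iPr2NEt, THF, 40 °C
Reagents that add atoms: carbon monoxide, [C-]#[O+]
Why: Palladium-catalysed carbonylative lactonisation (oxidative addition to the vinyl iodide, CO insertion, capture of the acylpalladium by the cis-disposed alcohol) should close the butenolide and supply C12 without touching the C6 stereocentre.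

Step 5
Reactants: 8 (5R)-5-[(1Z)-2-methylbuta-1,3-dien-1-yl]-3-[(TBS-oxy)methyl]furan-2(5H)-one
Product: 9 (5R)-3-(bromomethyl)-5-[(1Z)-2-methylbuta-1,3-dien-1-yl]furan-2(5H)-one
Conditions: Ph3PBr2, CH2Cl2, 0 °C to rt
Reagents that add atoms: dibromotriphenylphosphorane, BrP(Br)(c1ccccc1)(c1ccccc1)c1ccccc1
Why: The bromophosphonium reagent converts a primary silyl ether directly into the bromide (silyl transfer to bromide, then SN2 displacement of the alkoxyphosphonium) under non-basic conditions that spare the acidic butenolide γ-hydrogen.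

Step 6
Reactants: 10 dimethyl (2S)-2-hydroxybutanedioate (dimethyl L-malate)
Product: 12 dimethyl (2S,3E)-2-hydroxy-3-[(Ts-oxy)methylidene]butanedioate, via hydroxymethylidene malate 11 (not isolated)
Conditions: LiN(SiMe3)2 (2.2 equiv), THF, −78 to −20 °C; HCO2Me, −78 to 0 °C; aq. NH4Cl; then TsCl, N-methylimidazole, Et3N, MeCN, −15 °C
Reagents that add atoms: methyl formate, COC=O; 4-methylbenzenesulfonyl chloride, Cc1ccc(cc1)S(=O)(=O)Cl
Why: Crossed Claisen C-formylation at C10 under double deprotonation (the hydroxyl is carried as its alkoxide, which blocks β-elimination) is followed by enol O-sulfonylation under non-chelating amine conditions, which favour the E enol tosylate with the sulfonate anti to the ester.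

Step 7
Reactants: 12 dimethyl (2S,3E)-2-hydroxy-3-[(Ts-oxy)methylidene]butanedioate
Product: 13 dimethyl (2S,3E)-2-(TBS-oxy)-3-[(Ts-oxy)methylidene]butanedioate
Conditions: TBSOTf, 2,6-lutidine, CH2Cl2, −78 to 0 °C
Reagents that add atoms: tert-butyldimethylsilyl trifluoromethanesulfonate, CC(C)(C)[Si](C)(C)OS(=O)(=O)C(F)(F)F
Why: Standard silylation of the secondary alcohol gives the bulky, non-chelating C9 ether that the Felkin–Anh controlled addition of step 9 requires.

Step 8
Reactants: 13 dimethyl (2S,3E)-2-(TBS-oxy)-3-[(Ts-oxy)methylidene]butanedioate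
Product: 14 methyl (2E,3S)-4-oxo-3-(TBS-oxy)-2-[(Ts-oxy)methylidene]butanoate
Conditions: iBu2AlH (1.05 equiv), CH2Cl2, −78 °C; MeOH, aq. KNaC4H4O6
Reagents that add atoms: none
Why: Partial reduction should occur only at the α-silyloxy ester, whose aluminium hemiacetal is stabilised by the neighbouring oxygen, while the push-pull (vinylogous carbonate) ester is deactivated; the aldehyde is used at once.

Step 9
Reactants: 9 (5R)-3-(bromomethyl)-5-[(1Z)-2-methylbuta-1,3-dien-1-yl]furan-2(5H)-one; 14 methyl (2E,3S)-4-oxo-3-(TBS-oxy)-2-[(Ts-oxy)methylidene]butanoate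
Product: 15 methyl (2E,3S,4R)-4-hydroxy-4-{(2R,3R)-4-methylidene-2-[(1Z)-2-methylbuta-1,3-dien-1-yl]-5-oxooxolan-3-yl}-3-(TBS-oxy)-2-[(Ts-oxy)methylidene]butanoate
Conditions: In (metal powder), THF/H2O 1:1, rt
Reagents that add atoms: none
Why: In this indium Barbier allylation C7 of 9 attacks the aldehyde anti to the C6 dienyl group (trans lactone), the ring-locked E-type allyl unit reacts through a chair Zimmerman–Traxler transition state (anti C7/C8), and Felkin–Anh addition to the α-silyloxy aldehyde is the matched case, so the 8R alcohol (the C8 epimer needed for step 10) with the exocyclic C11=C13 should result.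

Step 10
Reactants: 15 methyl (2E,3S,4R)-4-hydroxy-4-{(2R,3R)-4-methylidene-2-[(1Z)-2-methylbuta-1,3-dien-1-yl]-5-oxooxolan-3-yl}-3-(TBS-oxy)-2-[(Ts-oxy)methylidene]butanoate; 16 (2S)-2-methylbutanoic acid
Product: 17 methyl (2E,3S,4S)-4-{[(2S)-2-methylbutanoyl]oxy}-4-{(2R,3S)-4-methylidene-2-[(1Z)-2-methylbuta-1,3-dien-1-yl]-5-oxooxolan-3-yl}-3-(TBS-oxy)-2-[(Ts-oxy)methylidene]butanoate
Conditions: PPh3, DIAD (slow addition), toluene, 0 °C to rt
Reagents that add atoms: none
Why: Mitsunobu esterification displaces the activated C8 oxygen by the carboxylate in an SN2 step, so the ester is installed and C8 is inverted to the required 8S in one operation.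

Step 11
Reactants: 17 methyl (2E,3S,4S)-4-{[(2S)-2-methylbutanoyl]oxy}-4-{(2R,3S)-4-methylidene-2-[(1Z)-2-methylbuta-1,3-dien-1-yl]-5-oxooxolan-3-yl}-3-(TBS-oxy)-2-[(Ts-oxy)methylidene]butanoate
Product: 19 methyl (1E,4Z,6R,7S,8S,9S)-8-{[(2S)-2-methylbutanoyl]oxy}-9-(TBS-oxy)germacra-1(10),4,11(13)-trien-12,6-olid-14-oate, via alkylborane 18 (not isolated)
Conditions: 9-BBN (1.5 equiv), THF, 0 °C to rt; then syringe-pump addition to Pd(dppf)Cl2 (20 mol %), AsPh3 (40 mol %), K3PO4 (3 M aq.), THF/DMF, 50 °C, 1 mM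
Reagents that add atoms: none
Why: 9-BBN adds to the unhindered, electron-rich terminal vinyl group of the 1,3-diene with boron at C2, after which zerovalent palladium inserts into the activated C1–O bond of the β-tosyloxy enoate, the phosphate-activated borane transmetallates and reductive elimination forms the C1(sp2)–C2(sp3) bond. The closest known reaction type is the B-alkyl Suzuki–Miyaura macrocyclisation of ω-boryl alkenyl halides and sulfonates. The ten-membered carbocycle is closed in endo mode with respect to C1=C10 (both alkene carbons end up in the ring), under high dilution. No stereocentre is created; the ring-cis geometry of C1=C10 follows from stereoretentive oxidative addition and reductive elimination on the E enol tosylate, and that of C4=C5 is inherited from compound 1. The step needs chemoselective hydroboration, which the electronic contrast between the diene terminus and the two acceptor alkenes (lactone methylidene, tosyloxy enoate) and the slow reaction of the trisubstituted C4=C5 should secure, and ring closure over oligomerisation, which the two cis-type alkenes and the trans-fused lactone favour by turning the chain ends toward each other.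

Step 12
Reactants: 19 methyl (1E,4Z,6R,7S,8S,9S)-8-{[(2S)-2-methylbutanoyl]oxy}-9-(TBS-oxy)germacra-1(10),4,11(13)-trien-12,6-olid-14-oate
Product: 20 methyl (1E,4Z,6R,7S,8S,9S)-9-hydroxy-8-{[(2S)-2-methylbutanoyl]oxy}germacra-1(10),4,11(13)-trien-12,6-olid-14-oate
Conditions: HF·pyridine, pyridine, THF, 0 °C to rt
Reagents that add atoms: none
Why: Buffered fluoride desilylation frees the C9 hydroxyl without base, so the C8 ester should not migrate and the lactone and enoate are untouched.

Step 13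
Reactants: 20 methyl (1E,4Z,6R,7S,8S,9S)-9-hydroxy-8-{[(2S)-2-methylbutanoyl]oxy}germacra-1(10),4,11(13)-trien-12,6-olid-14-oate
Product: 21 methyl (1R,4Z,6R,7S,8S,9R,10S)-1,10-epoxy-9-hydroxy-8-{[(2S)-2-methylbutanoyl]oxy}germacra-4,11(13)-dien-12,6-olid-14-oate (CNP0581690.1)
Conditions: Ti(OiPr)4 (1.2 equiv), tBuOOH (in decane), 4 Å molecular sieves, CH2Cl2, −20 °C
Reagents that add atoms: tert-butyl hydroperoxide, CC(C)(C)OO
Why: Hydroxyl-directed titanium alkoxide/hydroperoxide epoxidation (Sharpless-type system without tartrate) should oxidise only the allylic C1=C10 bond, and in the A(1,3)-minimised conformer with H9 eclipsing the ring-cis alkene the C9 alkoxide delivers oxygen to the face that gives the threo epoxy alcohol, i.e. 1R,10S.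

**Compound list**

1 | (2Z)-3-methylpent-2-en-4-yn-1-ol | C#C/C(C)=C\CO | starting material
2 | (2Z)-3-methylpenta-2,4-dien-1-ol | C=C/C(C)=C\CO | intermediate
3 | tert-butyldimethyl(prop-2-yn-1-yloxy)silane | C#CCO[Si](C)(C)C(C)(C)C | starting material
4 | (2Z)-3-methylpenta-2,4-dienal | C=C/C(C)=C\C=O | intermediate
5 | (4R,5Z)-6-methyl-1-(TBS-oxy)octa-5,7-dien-2-yn-4-ol | C=C/C(C)=C\[C@@H](O)C#CCO[Si](C)(C)C(C)(C)C | intermediate
6 | sodium (5R)-2,2-bis(2-methoxyethoxy)-5-[(1Z)-2-methylbuta-1,3-dien-1-yl]-3-[(TBS-oxy)methyl]-2,5-dihydro-1,2-oxaluminol-2-uide | [Na+].COCCO[Al-]1(OCCOC)O[C@H](/C=C(/C)C=C)C=C1CO[Si](C)(C)C(C)(C)C | intermediate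
7 | (2Z,4R,5Z)-2-iodo-6-methyl-1-(TBS-oxy)octa-2,5,7-trien-4-ol | C=C/C(C)=C\[C@@H](O)/C=C(\I)CO[Si](C)(C)C(C)(C)C | intermediate
8 | (5R)-5-[(1Z)-2-methylbuta-1,3-dien-1-yl]-3-[(TBS-oxy)methyl]furan-2(5H)-one | O=C1O[C@H](/C=C(/C)C=C)C=C1CO[Si](C)(C)C(C)(C)C | intermediate
9 | (5R)-3-(bromomethyl)-5-[(1Z)-2-methylbuta-1,3-dien-1-yl]furan-2(5H)-one | O=C1O[C@H](/C=C(/C)C=C)C=C1CBr | intermediate
10 | dimethyl (2S)-2-hydroxybutanedioate (dimethyl L-malate) | COC(=O)C[C@H](O)C(=O)OC | starting material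
11 | dimethyl (2S,3Z)-2-hydroxy-3-(hydroxymethylidene)butanedioate (enol of the 3-formyl malate) | COC(=O)/C(=C\O)[C@H](O)C(=O)OC | intermediate
12 | dimethyl (2S,3E)-2-hydroxy-3-[(Ts-oxy)methylidene]butanedioate | COC(=O)[C@@H](O)/C(C(=O)OC)=C\OS(=O)(=O)c1ccc(C)cc1 | intermediate
13 | dimethyl (2S,3E)-2-(TBS-oxy)-3-[(Ts-oxy)methylidene]butanedioate | COC(=O)[C@@H](O[Si](C)(C)C(C)(C)C)/C(C(=O)OC)=C\OS(=O)(=O)c1ccc(C)cc1 | intermediate
14 | methyl (2E,3S)-4-oxo-3-(TBS-oxy)-2-[(Ts-oxy)methylidene]butanoate | O=C[C@@H](O[Si](C)(C)C(C)(C)C)/C(C(=O)OC)=C\OS(=O)(=O)c1ccc(C)cc1 | intermediate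
15 | methyl (2E,3S,4R)-4-hydroxy-4-{(2R,3R)-4-methylidene-2-[(1Z)-2-methylbuta-1,3-dien-1-yl]-5-oxooxolan-3-yl}-3-(TBS-oxy)-2-[(Ts-oxy)methylidene]butanoate | C=C1C(=O)O[C@H](/C=C(/C)C=C)[C@H]1[C@@H](O)[C@@H](O[Si](C)(C)C(C)(C)C)/C(C(=O)OC)=C\OS(=O)(=O)c2ccc(C)cc2 | intermediate
16 | (2S)-2-methylbutanoic acid | CC[C@H](C)C(=O)O | starting material
17 | methyl (2E,3S,4S)-4-{[(2S)-2-methylbutanoyl]oxy}-4-{(2R,3S)-4-methylidene-2-[(1Z)-2-methylbuta-1,3-dien-1-yl]-5-oxooxolan-3-yl}-3-(TBS-oxy)-2-[(Ts-oxy)methylidene]butanoate | C=C1C(=O)O[C@H](/C=C(/C)C=C)[C@H]1[C@H](OC(=O)[C@@H](C)CC)[C@@H](O[Si](C)(C)C(C)(C)C)/C(C(=O)OC)=C\OS(=O)(=O)c2ccc(C)cc2 | intermediate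
18 | methyl (2E,3S,4S)-4-{(2R,3S)-2-[(1Z)-4-(9-borabicyclo[3.3.1]nonan-9-yl)-2-methylbut-1-en-1-yl]-4-methylidene-5-oxooxolan-3-yl}-4-{[(2S)-2-methylbutanoyl]oxy}-3-(TBS-oxy)-2-[(Ts-oxy)methylidene]butanoate | C=C1C(=O)O[C@H](/C=C(/C)CCB2C3CCCC2CCC3)[C@H]1[C@H](OC(=O)[C@@H](C)CC)[C@@H](O[Si](C)(C)C(C)(C)C)/C(C(=O)OC)=C\OS(=O)(=O)c4ccc(C)cc4 | intermediate
19 | methyl (1E,4Z,6R,7S,8S,9S)-8-{[(2S)-2-methylbutanoyl]oxy}-9-(TBS-oxy)germacra-1(10),4,11(13)-trien-12,6-olid-14-oate | C=C1C(=O)O[C@@H]2/C=C(/C)CC/C=C(/C(=O)OC)[C@H](O[Si](C)(C)C(C)(C)C)[C@@H](OC(=O)[C@@H](C)CC)[C@@H]12 | intermediate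
20 | methyl (1E,4Z,6R,7S,8S,9S)-9-hydroxy-8-{[(2S)-2-methylbutanoyl]oxy}germacra-1(10),4,11(13)-trien-12,6-olid-14-oate | C=C1C(=O)O[C@@H]2/C=C(/C)CC/C=C(/C(=O)OC)[C@H](O)[C@@H](OC(=O)[C@@H](C)CC)[C@@H]12 | intermediate
21 | methyl (1R,4Z,6R,7S,8S,9R,10S)-1,10-epoxy-9-hydroxy-8-{[(2S)-2-methylbutanoyl]oxy}germacra-4,11(13)-dien-12,6-olid-14-oate (CNP0581690.1) | C=C1C(=O)O[C@@H]2/C=C(/C)CC[C@H]3O[C@@]3(C(=O)OC)[C@H](O)[C@@H](OC(=O)[C@@H](C)CC)[C@@H]12 | target

**Step count and risks**

Total step count: 13. Longest linear sequence: 10 steps (steps 1–5, then 9–13).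

The three steps most likely to fail:

First, step 11. Transmetallation of the alkylborane at the hindered enol tosylate may be slow, so protodeboronation, β-hydride elimination or intermolecular coupling could outrun ten-membered ring closure, and the aqueous base may attack the methylidene lactone. The fallback sets out from 17 and makes the same C1–C2 bond without base. Hydroboration with 9-BBN followed by oxidative work-up (NaBO3·4H2O) would give the primary alcohol F1, which I2, PPh3 and 2,6-lutidine would convert into the primary iodide F2. Zinc insertion (Zn dust, LiCl, THF) and intramolecular Negishi coupling with Pd(dppf)Cl2 under high dilution would then close the ring and return to the route at 19.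

Second, step 10. The carbinol is flanked by two branched carbons, so E2 elimination toward C7 or simple failure of the SN2 displacement may prevail, and free azodicarboxylate may react with the diene. The fallback sets out from 15. Dess–Martin oxidation would give the C8 ketone F3, and Luche reduction (NaBH4, CeCl3·7H2O, MeOH, −78 °C) should deliver hydride anti to the C9 silyloxy group (Felkin–Anh) to give the 8S alcohol F4. Steglich esterification of F4 with 16 (DCC, DMAP, CH2Cl2) returns to the route at 17.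

Third, step 13. Oxygen transfer to the electron-poor C1=C10 bond may be too slow, so titanium-mediated transesterification or lactone opening could take over, or delivery may go to the wrong face. The fallback sets out from 20 and uses a nucleophilic oxidant after masking the more reactive lactone acceptor. Me2NH (THF, 0 °C) would add to C13 to give the amine adduct F5. Lithium tert-butyl peroxide (tBuOOH, nBuLi, THF, −20 °C), held by the lithium C9 alkoxide, would then epoxidise the enoate in Weitz–Scheffer fashion to the epoxy amine F6. N-methylation with MeI and elimination with NaHCO3 regenerate the methylidene lactone and return to the route at 21.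

Further compounds

F1 | step 11 | methyl (2E,3S,4S)-4-{(2R,3S)-2-[(1Z)-4-hydroxy-2-methylbut-1-en-1-yl]-4-methylidene-5-oxooxolan-3-yl}-4-{[(2S)-2-methylbutanoyl]oxy}-3-(TBS-oxy)-2-[(Ts-oxy)methylidene]butanoate | C=C1C(=O)O[C@H](/C=C(/C)CCO)[C@H]1[C@H](OC(=O)[C@@H](C)CC)[C@@H](O[Si](C)(C)C(C)(C)C)/C(C(=O)OC)=C\OS(=O)(=O)c2ccc(C)cc2
F2 | step 11 | methyl (2E,3S,4S)-4-{(2R,3S)-2-[(1Z)-4-iodo-2-methylbut-1-en-1-yl]-4-methylidene-5-oxooxolan-3-yl}-4-{[(2S)-2-methylbutanoyl]oxy}-3-(TBS-oxy)-2-[(Ts-oxy)methylidene]butanoate | C=C1C(=O)O[C@H](/C=C(/C)CCI)[C@H]1[C@H](OC(=O)[C@@H](C)CC)[C@@H](O[Si](C)(C)C(C)(C)C)/C(C(=O)OC)=C\OS(=O)(=O)c2ccc(C)cc2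
F3 | step 10 | methyl (2E,3S)-4-{(2R,3S)-4-methylidene-2-[(1Z)-2-methylbuta-1,3-dien-1-yl]-5-oxooxolan-3-yl}-4-oxo-3-(TBS-oxy)-2-[(Ts-oxy)methylidene]butanoate | C=C1C(=O)O[C@H](/C=C(/C)C=C)[C@H]1C(=O)[C@@H](O[Si](C)(C)C(C)(C)C)/C(C(=O)OC)=C\OS(=O)(=O)c2ccc(C)cc2
F4 | step 10 | methyl (2E,3S,4S)-4-hydroxy-4-{(2R,3R)-4-methylidene-2-[(1Z)-2-methylbuta-1,3-dien-1-yl]-5-oxooxolan-3-yl}-3-(TBS-oxy)-2-[(Ts-oxy)methylidene]butanoate | C=C1C(=O)O[C@H](/C=C(/C)C=C)[C@H]1[C@H](O)[C@@H](O[Si](C)(C)C(C)(C)C)/C(C(=O)OC)=C\OS(=O)(=O)c2ccc(C)cc2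
F5 | step 13 | methyl (1E,4Z,6R,7S,8S,9S,11R)-13-(dimethylamino)-9-hydroxy-8-{[(2S)-2-methylbutanoyl]oxy}germacra-1(10),4-dien-12,6-olid-14-oate | CN(C)C[C@@H]1C(=O)O[C@@H]2/C=C(/C)CC/C=C(/C(=O)OC)[C@H](O)[C@@H](OC(=O)[C@@H](C)CC)[C@@H]12
F6 | step 13 | methyl (1R,4Z,6R,7S,8S,9R,10S,11R)-13-(dimethylamino)-1,10-epoxy-9-hydroxy-8-{[(2S)-2-methylbutanoyl]oxy}germacr-4-en-12,6-olid-14-oate | CN(C)C[C@@H]1C(=O)O[C@@H]2/C=C(/C)CC[C@H]3O[C@@]3(C(=O)OC)[C@H](O)[C@@H](OC(=O)[C@@H](C)CC)[C@@H]12
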